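**Retrosynthetic overview**

1. The strategy rests on one reading of the target: butenolide carbons C2 (carbonyl), C3, C4 (Br), C5 and the exocyclic C6, together with one extra carboxyl carbon on C6, are the six ring carbons of a 3-alkyl-4,5-dibromocatechol cut between its two C–OH carbons.
2. Backwards from the target: O–Si cleavage; C6–I back to C6–CO2H (iododecarboxylation); then the O1–C5 lactone bond and the catechol C(OH)–C(OH) bond in one operation (ring cleavage, then lactonisation with loss of the C5 bromide).
3. The catechol comes from its bis-MOM ether; the (R)-carbinol from CBS reduction of the aryl propyl ketone; the aryl–carbon bond from ortho-lithiation of bis-MOM 4,5-dibromocatechol (H between OMOM and Br) and butanal. Both bromines are bought in place, because bromination next to a branched silyloxyalkyl group would not be regioselective.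
4. Ring order: the benzene ring is carried from the start and destroyed in step 7, where the only ring of the target, the butenolide (O1, C2–C5), is closed.

Key step: step 7

**Route**

Step 1
Reactants: 1 4,5-dibromobenzene-1,2-diol; 2 chloromethyl methyl ether
Product: 3 1,2-dibromo-4,5-bis(methoxymethoxy)benzene
Conditions: MOMCl (2.6 equiv), iPr2NEt (3 equiv), CH2Cl2, 0 °C → rt
Reagents that add atoms: chloromethyl methyl ether, COCCl
Why: O-alkylation of both acidic phenols by the α-chloro ether (MOM protection) masks the catechol as a bis-acetal that later directs the ortho-lithiation.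

Step 2
Reactants: 3 1,2-dibromo-4,5-bis(methoxymethoxy)benzene; 4 butanal
Product: 6 rac-1-[2,3-dibromo-5,6-bis(methoxymethoxy)phenyl]butan-1-ol, via aryllithium 5 (not isolated)
Conditions: LiN(iPr)2 (1.15 equiv), THF, −78 °C; butanal, −78 °C; aq. NH4Cl
Reagents that add atoms: butanal, CCCC=O
Why: Directed ortho-metalation removes one of the two equivalent ring hydrogens, each flanked by a coordinating OMOM group and an acidifying bromine, and the aryllithium, which should be stable at −78 °C, adds to the aldehyde to give the racemic carbinol.

Step 3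
Reactants: 6 rac-1-[2,3-dibromo-5,6-bis(methoxymethoxy)phenyl]butan-1-ol
Product: 7 1-[2,3-dibromo-5,6-bis(methoxymethoxy)phenyl]butan-1-one
Conditions: Dess–Martin periodinane, NaHCO3, CH2Cl2, rt
Reagents that add atoms: none
Why: Dess–Martin oxidation takes the hindered benzylic alcohol to the ketone under buffered conditions that leave the MOM acetals and aryl bromides untouched.

Step 4
Reactants: 7 1-[2,3-dibromo-5,6-bis(methoxymethoxy)phenyl]butan-1-one
Product: 8 (1R)-1-[2,3-dibromo-5,6-bis(methoxymethoxy)phenyl]butan-1-ol
Conditions: (S)-Me-CBS oxazaborolidine [(3aS)-1-methyl-3,3-diphenyltetrahydro-1H,3H-pyrrolo[1,2-c][1,3,2]oxazaborole] (0.3 equiv), BH3·SMe2, THF, −20 → 0 °C; MeOH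
Reagents that add atoms: none
Why: Corey–Bakshi–Shibata reduction, in which the di-ortho-substituted aryl group takes the large position and propyl the small one, so the (S)-catalyst (the one that gives (R)-1-phenylethanol from acetophenone) should deliver hydride to the face that gives the (R)-carbinol.

Step 5
Reactants: 8 (1R)-1-[2,3-dibromo-5,6-bis(methoxymethoxy)phenyl]butan-1-ol; 9 tert-butyl(chloro)diphenylsilane
Product: 10 tert-butyl{(1R)-1-[2,3-dibromo-5,6-bis(methoxymethoxy)phenyl]butoxy}diphenylsilane
Conditions: TBDPSCl, imidazole, DMAP (4-(dimethylamino)pyridine, cat.), DMF, 45 °C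
Reagents that add atoms: tert-butyl(chloro)diphenylsilane, CC(C)(C)[Si](Cl)(c1ccccc1)c1ccccc1
Why: Imidazole/DMAP-promoted O-silylation (gentle heating allows for the two ortho substituents) installs a silyl ether that outlasts the acidic MOM cleavage and the acetic acid medium of the key step, without touching the C–O bond of the stereocentre.

Step 6
Reactants: 10 tert-butyl{(1R)-1-[2,3-dibromo-5,6-bis(methoxymethoxy)phenyl]butoxy}diphenylsilane
Product: 11 4,5-dibromo-3-[(1R)-1-(tert-butyldiphenylsilyloxy)butyl]benzene-1,2-diol
Conditions: HCl (1.25 M in MeOH), CH2Cl2, 0 °C → rt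
Reagents that add atoms: none
Why: Acid-catalysed acetal exchange with methanol removes both aryl MOM groups as dimethoxymethane, which should be easy because the dibromocatechol is a good leaving group, while the TBDPS ether is stable to dilute methanolic HCl at room temperature.

Step 7
Reactants: 11 4,5-dibromo-3-[(1R)-1-(tert-butyldiphenylsilyloxy)butyl]benzene-1,2-diol; 12 peracetic acid
Product: 16 (2Z)-2-[3-bromo-4-[(1R)-1-(tert-butyldiphenylsilyloxy)butyl]-5-oxofuran-2(5H)-ylidene]acetic acid, via ortho-quinone 13 (not isolated), via muconic anhydride 14 (not isolated), via cis,cis-muconic acid 15 (not isolated)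
Conditions: AcOOH (2.2 equiv, in AcOH), NaOAc (1.5 equiv), AcOH–EtOAc, 10 °C → rt, dark; Me2S; then H2O, 45 °C
Reagents that add atoms: peracetic acid, CC(=O)OO; water, O
Why: Proposed new method: the peracid oxidises the catechol to the ortho-quinone 13 and then inserts oxygen between the two carbonyl carbons (Baeyer–Villiger-type, with migration of the acyl carbon) to give the seven-membered anhydride 14, which water opens to the diacid 15 with both ring-derived cis double bonds intact; after the excess peracid has been reduced, the carboxyl on the alkyl-bearing carbon adds through oxygen to the bromine-bearing C5, the β-carbon of the unbranched acrylic acid terminus, and the resulting acid enol expels bromide, an addition–elimination that forms O1–C5 and restores C5=C6. The closest known reactions are the peracetic acid cleavage of catechols and halocatechols to cis,cis-muconic acids and the acid-promoted or enzymatic cycloisomerisation of 3-halomuconic acids to 5-(carboxymethylene)butenolides with loss of halide; running both in one flask on a 2-alkyl-3,4-dibromomuconic acid is what is new. The butenolide closes 5-exo-trig, the attacked C5=C6 bond lying outside the new ring. No stereocentre is made and the carbinol centre is not involved; the exocyclic alkene should settle as Z, with the carboxyl syn to O1 and away from the C4 bromine, because the C5-bromo intermediate can rotate before bromide leaves and the product can equilibrate in warm acetic acid. The step needs the C2 carboxyl to attack C5 and not the other carboxyl to attack C4: C4 is the β-carbon of a tetrasubstituted, α-branched acrylic acid shielded by the silyloxybutyl group, C5 belongs to a trisubstituted acrylic acid with a free α-CH, and the cis geometry inherited from the ring already holds the C2 carboxyl over C5. Reducing the peracid before the warm stage keeps the liberated bromide from being oxidised to bromine, and NaOAc takes up the HBr so that the silyl ether survives.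

Step 8
Reactants: 16 (2Z)-2-[3-bromo-4-[(1R)-1-(tert-butyldiphenylsilyloxy)butyl]-5-oxofuran-2(5H)-ylidene]acetic acid; 17 N-iodosuccinimide
Product: 18 (5Z)-4-bromo-3-[(1R)-1-(tert-butyldiphenylsilyloxy)butyl]-5-(iodomethylidene)furan-2(5H)-one
Conditions: NIS (1.2 equiv), LiOAc (0.2 equiv), MeCN–H2O 19:1, rt, dark
Reagents that add atoms: N-iodosuccinimide, O=C1CCC(=O)N1I
Why: Hunsdiecker-type halodecarboxylation of an α,β-unsaturated acid with an N-halosuccinimide and catalytic acetate, in which iodine attacks C6 ipso to the carboxylate (the nucleophilic end of the O1–C5=C6 enol ester) and CO2 leaves anti to it by least motion, so iodine should take the place of the carboxyl syn to O1 (Z), which is also the less strained isomer because it keeps iodine away from the C4 bromine.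

Step 9
Reactants: 18 (5Z)-4-bromo-3-[(1R)-1-(tert-butyldiphenylsilyloxy)butyl]-5-(iodomethylidene)furan-2(5H)-one
Product: 19 (5Z)-4-bromo-3-[(1R)-1-hydroxybutyl]-5-(iodomethylidene)furan-2(5H)-one
Conditions: HF·pyridine, THF, 0 °C → rt, dark
Reagents that add atoms: none
Why: Fluoride cleavage of the Si–O bond under acidic conditions frees the (R)-alcohol without exposing the base- and nucleophile-sensitive 4-bromo-5-ylidenebutenolide to basic fluoride, and neither the C–O bond of the stereocentre nor the alkene geometry is involved.

**Compound list**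

1 | 4,5-dibromobenzene-1,2-diol | Oc1cc(Br)c(Br)cc1O | starting material
2 | chloromethyl methyl ether | COCCl | starting material
3 | 1,2-dibromo-4,5-bis(methoxymethoxy)benzene | COCOc1cc(Br)c(Br)cc1OCOC | intermediate
4 | butanal | CCCC=O | starting material
5 | [2,3-dibromo-5,6-bis(methoxymethoxy)phenyl]lithium | [Li]c1c(OCOC)c(OCOC)cc(Br)c1Br | intermediate
6 | rac-1-[2,3-dibromo-5,6-bis(methoxymethoxy)phenyl]butan-1-ol | CCCC(O)c1c(OCOC)c(OCOC)cc(Br)c1Br | intermediate
7 | 1-[2,3-dibromo-5,6-bis(methoxymethoxy)phenyl]butan-1-one | CCCC(=O)c1c(OCOC)c(OCOC)cc(Br)c1Br | intermediate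
8 | (1R)-1-[2,3-dibromo-5,6-bis(methoxymethoxy)phenyl]butan-1-ol | CCC[C@@H](O)c1c(OCOC)c(OCOC)cc(Br)c1Br | intermediate
9 | tert-butyl(chloro)diphenylsilane | CC(C)(C)[Si](Cl)(c1ccccc1)c1ccccc1 | starting material
10 | tert-butyl{(1R)-1-[2,3-dibromo-5,6-bis(methoxymethoxy)phenyl]butoxy}diphenylsilane | CCC[C@@H](O[Si](c1ccccc1)(c1ccccc1)C(C)(C)C)c1c(OCOC)c(OCOC)cc(Br)c1Br | intermediate
11 | 4,5-dibromo-3-[(1R)-1-(tert-butyldiphenylsilyloxy)butyl]benzene-1,2-diol | CCC[C@@H](O[Si](c1ccccc1)(c1ccccc1)C(C)(C)C)c1c(O)c(O)cc(Br)c1Br | intermediate
12 | peracetic acid | CC(=O)OO | starting material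
13 | 4,5-dibromo-3-[(1R)-1-(tert-butyldiphenylsilyloxy)butyl]cyclohexa-3,5-diene-1,2-dione | CCC[C@@H](O[Si](c1ccccc1)(c1ccccc1)C(C)(C)C)C1=C(Br)C(Br)=CC(=O)C1=O | intermediate
14 | 4,5-dibromo-3-[(1R)-1-(tert-butyldiphenylsilyloxy)butyl]oxepine-2,7-dione | CCC[C@@H](O[Si](c1ccccc1)(c1ccccc1)C(C)(C)C)C1=C(Br)C(Br)=CC(=O)OC1=O | intermediate
15 | (2E,4E)-3,4-dibromo-2-[(1R)-1-(tert-butyldiphenylsilyloxy)butyl]hexa-2,4-dienedioic acid, the cis,cis-muconic acid (chain and carboxyls cis on both double bonds; E by the sequence rule only because bromine outranks carbon) | CCC[C@@H](O[Si](c1ccccc1)(c1ccccc1)C(C)(C)C)/C(C(=O)O)=C(Br)/C(Br)=C\C(=O)O | intermediate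
16 | (2Z)-2-[3-bromo-4-[(1R)-1-(tert-butyldiphenylsilyloxy)butyl]-5-oxofuran-2(5H)-ylidene]acetic acid | CCC[C@@H](O[Si](c1ccccc1)(c1ccccc1)C(C)(C)C)C1=C(Br)/C(=C/C(=O)O)OC1=O | intermediate
17 | N-iodosuccinimide | O=C1CCC(=O)N1I | starting material
18 | (5Z)-4-bromo-3-[(1R)-1-(tert-butyldiphenylsilyloxy)butyl]-5-(iodomethylidene)furan-2(5H)-one | CCC[C@@H](O[Si](c1ccccc1)(c1ccccc1)C(C)(C)C)C1=C(Br)/C(=C/I)OC1=O | intermediate
19 | (5Z)-4-bromo-3-[(1R)-1-hydroxybutyl]-5-(iodomethylidene)furan-2(5H)-one | CCC[C@@H](O)C1=C(Br)/C(=C/I)OC1=O | target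

**Step count and risks**

Total steps: 9. Longest linear sequence: 9 (steps 1 to 9, from 4,5-dibromobenzene-1,2-diol).

Steps most likely to fail:

1. Step 7 (proposed new method). Lactonisation may proceed through the wrong carboxyl onto C4. Bromide released while peracid is still present may be oxidised to bromine, which would then brominate the product. The silyl ether may be lost in the warm acid. The fallback uses known reactions, run stepwise with the two carboxyls differentiated; it sets out from catechol 11 and returns at acid 16. NaIO4 in CH2Cl2–H2O oxidises 11 to the ortho-quinone 13, which is isolated. mCPBA in dry CH2Cl2 inserts oxygen to give the anhydride 14; no water is present, so no carboxyl is free while oxidant remains. 4-Methoxybenzyl alcohol with catalytic DMAP opens 14 at the unhindered carbonyl remote from the silyloxybutyl group to give the half ester (2E,4E)-3,4-dibromo-2-[(1R)-1-(tert-butyldiphenylsilyloxy)butyl]-6-[(4-methoxyphenyl)methoxy]-6-oxohexa-2,4-dienoic acid F1, in which only the C2 carboxyl is free. NaOAc in AcOH at 45 °C closes the lactone by conjugate addition–elimination at the β-bromoacrylate carbon to give 4-methoxybenzyl (2Z)-2-[3-bromo-4-[(1R)-1-(tert-butyldiphenylsilyloxy)butyl]-5-oxofuran-2(5H)-ylidene]acetate F2. TFA with Et3SiH in CH2Cl2 at 0 °C removes the ester group and returns to 16.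

2. Step 8. The cross-conjugated enol ester alkene may be too electron-poor for ipso attack by NIS, so that iodination stalls, or the alkene geometry may scramble. The fallback sets out from 16 and returns at 18 by a two-stage addition–fragmentation. ICl in CH2Cl2 at −20 °C adds across C5=C6, iodine to C6 and chloride to the acetal-like C5, to give 2-[3-bromo-4-[(1R)-1-(tert-butyldiphenylsilyloxy)butyl]-2-chloro-5-oxo-2,5-dihydrofuran-2-yl]-2-iodoacetic acid F3 as a diastereomer mixture. Et3N in DMF then triggers decarboxylative loss of chloride (Grob-type fragmentation of a β-halo carboxylate) to give 18. Because C5 of the adduct ionises readily, the alkene should settle to the Z isomer, if need be after equilibration with a trace of I2 in daylight.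

3. Step 4. Facial selectivity may be poor because the twisted di-ortho-substituted aryl group and the propyl chain are less well differentiated than in a simple aryl alkyl ketone. The fallback sets the stereocentre in a C–C bond formation; it sets out from 3 and returns at 8. Compound 3 is lithiated as in step 2 to 5 and quenched with DMF to give 2,3-dibromo-5,6-bis(methoxymethoxy)benzaldehyde F4. The B-allyldiisopinocampheylborane of the (−)-α-pinene series, made from (+)-Ipc2BOMe and allylmagnesium bromide (CH2=CHCH2MgBr) and enantiomeric to the reagent that gives (S)-carbinols from aryl aldehydes, is added in Et2O at −78 °C and worked up with NaOH/H2O2. Reagent-controlled allylboration through a chair transition state should give (1R)-1-[2,3-dibromo-5,6-bis(methoxymethoxy)phenyl]but-3-en-1-ol F5. Diimide (2-nitrobenzenesulfonyl hydrazide, Et3N, CH2Cl2) saturates the terminal alkene without touching the aryl bromides and gives 8.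

Further compounds
F1 | step 7 | (2E,4E)-3,4-dibromo-2-[(1R)-1-(tert-butyldiphenylsilyloxy)butyl]-6-[(4-methoxyphenyl)methoxy]-6-oxohexa-2,4-dienoic acid | CCC[C@@H](O[Si](c1ccccc1)(c1ccccc1)C(C)(C)C)/C(C(=O)O)=C(Br)/C(Br)=C\C(=O)OCc1ccc(OC)cc1
F2 | step 7 | 4-methoxybenzyl (2Z)-2-[3-bromo-4-[(1R)-1-(tert-butyldiphenylsilyloxy)butyl]-5-oxofuran-2(5H)-ylidene]acetate | CCC[C@@H](O[Si](c1ccccc1)(c1ccccc1)C(C)(C)C)C1=C(Br)/C(=C/C(=O)OCc2ccc(OC)cc2)OC1=O
F3 | step 8 | 2-[3-bromo-4-[(1R)-1-(tert-butyldiphenylsilyloxy)butyl]-2-chloro-5-oxo-2,5-dihydrofuran-2-yl]-2-iodoacetic acid (diastereomer mixture) | CCC[C@@H](O[Si](c1ccccc1)(c1ccccc1)C(C)(C)C)C1=C(Br)C(Cl)(C(I)C(=O)O)OC1=O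
F4 | step 4 | 2,3-dibromo-5,6-bis(methoxymethoxy)benzaldehyde | O=Cc1c(OCOC)c(OCOC)cc(Br)c1Br
F5 | step 4 | (1R)-1-[2,3-dibromo-5,6-bis(methoxymethoxy)phenyl]but-3-en-1-ol | C=CC[C@@H](O)c1c(OCOC)c(OCOC)cc(Br)c1Br
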